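**Plan**
1. Retrosynthesis: the quaternary C1 carries an acyloxy group and a carboxyl group on one carbon, which is the adduct of a ketone, a carboxylic acid and an isocyanide. Cutting C1–CO2H and O1–caffeoyl together (Passerini) exposes C1(=O)–C2H2–C3H(OH), a β-hydroxy ketone inside the cyclohexane ring, and this is cut at C2–C3.
2. The open chain is an alkynal in which C1≡C2 is a latent α-metallated methyl ketone and C3 is the aldehyde. It is cut further at O4–succinyl, O5–caffeoyl and C5–C6, back to (R)-glyceraldehyde acetonide, propargyl bromide, di-O-acetylcaffeic acid and mono-tert-butyl succinate.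
3. Forward: C5–C6 is joined, O5 and then O4 are esterified on the chain, the six-membered ring is closed at C2–C3, C1 is built last, and the protecting groups are removed. The ring closure creates 3-OH as the only free hydroxyl of the ring, so the ring oxygens never have to be told apart.
4. Stereochemistry: C4 comes from D-glyceraldehyde. C5 is set by Felkin–Anh propargylation followed by Mitsunobu inversion. C3 is set in the ring closure (hydroxyl trans to O5, cis to O4). C1 is set by equatorial attack of the isocyanide, anti to the axial 3-OH.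

Key step: step 8

Remark: atoms are numbered as in quinic acid (C1 quaternary, C3 free OH, C4 succinyl, C5 caffeoyl, C7 carboxyl); compounds 4 and 8 are taken as purchasable (4 is otherwise one acetylation away from caffeic acid).

**Step 1**
Reactants: 1 (R)-2,2-dimethyl-1,3-dioxolane-4-carbaldehyde; 2 3-bromoprop-1-yne
Product: 3 (S)-1-[(R)-2,2-dimethyl-1,3-dioxolan-4-yl]but-3-yn-1-ol
Conditions: Zn dust, THF/sat. aq. NH4Cl, 0 °C to rt
Reagents that add atoms: none
Why: Barbier-type propargylation in which the allenylzinc species adds by SE2' to give the homopropargylic alcohol, and Felkin–Anh attack on the α-alkoxy aldehyde should favour the anti (S) carbinol at C5.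

**Step 2**
Reactants: 3 (S)-1-[(R)-2,2-dimethyl-1,3-dioxolan-4-yl]but-3-yn-1-ol; 4 (E)-3-(3,4-diacetoxyphenyl)prop-2-enoic acid
Product: 5 (R)-1-[(R)-2,2-dimethyl-1,3-dioxolan-4-yl]but-3-yn-1-yl (E)-3-(3,4-diacetoxyphenyl)prop-2-enoate
Conditions: PPh3, DIAD, toluene/THF, 0 °C to rt
Reagents that add atoms: none
Why: Mitsunobu esterification, in which SN2 displacement of the alkoxyphosphonium ion by the carboxylate inverts C5 to R, so the anti adduct becomes the syn (threo) C4/C5 array while the 5-O-caffeoyl ester is installed.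

**Step 3**
Reactants: 5 (R)-1-[(R)-2,2-dimethyl-1,3-dioxolan-4-yl]but-3-yn-1-yl (E)-3-(3,4-diacetoxyphenyl)prop-2-enoate
Product: 6 (2R,3R)-1,2-dihydroxyhex-5-yn-3-yl (E)-3-(3,4-diacetoxyphenyl)prop-2-enoate
Conditions: CF3CO2H/H2O (9:1), CH2Cl2, 0 °C, short contact, toluene azeotrope
Reagents that add atoms: none
Why: Acid hydrolysis of the terminal acetonide is fast at 0 °C, and the short, cold, base-free contact should avoid O5-to-O4 acyl migration.

**Step 4**
Reactants: 6 (2R,3R)-1,2-dihydroxyhex-5-yn-3-yl (E)-3-(3,4-diacetoxyphenyl)prop-2-enoate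
Product: 7 (2R,3R)-2-hydroxy-1-(triethylsilyloxy)hex-5-yn-3-yl (E)-3-(3,4-diacetoxyphenyl)prop-2-enoate
Conditions: Et3SiCl (1.05 equiv), pyridine, CH2Cl2, −20 °C
Reagents that add atoms: chlorotriethylsilane, CC[Si](Cl)(CC)CC
Why: Kinetically selective silylation of the primary C3 hydroxyl over the hindered secondary C4 hydroxyl, with a weak base that leaves the aryl acetates and the O5 ester in place.

**Step 5**
Reactants: 7 (2R,3R)-2-hydroxy-1-(triethylsilyloxy)hex-5-yn-3-yl (E)-3-(3,4-diacetoxyphenyl)prop-2-enoate; 8 4-tert-butoxy-4-oxobutanoic acid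
Product: 9 tert-butyl (2R,3R)-3-{[(E)-3-(3,4-diacetoxyphenyl)prop-2-enoyl]oxy}-1-(triethylsilyloxy)hex-5-yn-2-yl butanedioate
Conditions: DIC, DMAP (cat.), CH2Cl2, 0 °C
Reagents that add atoms: none
Why: Steglich esterification of the only free hydroxyl (O4) with the succinic half ester, run cold with little DMAP so that acylation outruns acyl migration.

**Step 6**
Reactants: 9 tert-butyl (2R,3R)-3-{[(E)-3-(3,4-diacetoxyphenyl)prop-2-enoyl]oxy}-1-(triethylsilyloxy)hex-5-yn-2-yl butanedioate
Product: 10 tert-butyl (2R,3R)-3-{[(E)-3-(3,4-diacetoxyphenyl)prop-2-enoyl]oxy}-1-hydroxyhex-5-yn-2-yl butanedioate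
Conditions: HF·pyridine, pyridine/THF, 0 °C
Reagents that add atoms: none
Why: Fluoride-mediated desilylation under buffered, non-basic conditions frees the primary alcohol while the tert-butyl ester, aryl acetates and both alkyl esters stay in place.

**Step 7**
Reactants: 10 tert-butyl (2R,3R)-3-{[(E)-3-(3,4-diacetoxyphenyl)prop-2-enoyl]oxy}-1-hydroxyhex-5-yn-2-yl butanedioate
Product: 11 tert-butyl (2S,3R)-3-{[(E)-3-(3,4-diacetoxyphenyl)prop-2-enoyl]oxy}-1-oxohex-5-yn-2-yl butanedioate
Conditions: Dess–Martin periodinane, NaHCO3, CH2Cl2, 0 °C to rt; used at once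
Reagents that add atoms: none
Why: Dess–Martin oxidation under buffered neutral conditions should give the α-acyloxy aldehyde without epimerisation at C4 or β-elimination of the C5 ester.

**Step 8**
Reactants: 11 tert-butyl (2S,3R)-3-{[(E)-3-(3,4-diacetoxyphenyl)prop-2-enoyl]oxy}-1-oxohex-5-yn-2-yl butanedioate
Product: 13 tert-butyl (1R,2R,6R)-2-{[(E)-3-(3,4-diacetoxyphenyl)prop-2-enoyl]oxy}-6-hydroxy-4-oxocyclohexyl butanedioate, via α-mercurio ketone aldehyde 12 (not isolated)
Conditions: Hg(OCOCF3)2 (10 mol %), acetone/H2O (4:1), rt to 35 °C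
Reagents that add atoms: water, O
Why: Proposed new method: divalent mercury and water add across the terminal alkyne in the Markovnikov sense (Kucherov-type hydration, oxygen at C1, mercury at C2), and the resulting α-mercurio methyl ketone 12 is the same kind of intermediate that closes in the Ferrier carbocyclization of 6-deoxyhex-5-enopyranosides, the closest known reaction type, so it should add to the C3 aldehyde as a mercury enolate instead of being protonated. The cyclohexane ring is closed between C2 and C3 in a 6-(enolendo)-exo-trig aldol mode. The new C3 stereocentre is set in a chair transition state with the C4 and C5 acyloxy groups equatorial and the aldehyde oxygen axial and bridged to mercury, the sense established for Ferrier carbocyclizations (new hydroxyl trans to the oxygen two carbons away, here O5, hence cis to O4). The step needs a regiodefined enolate and an aldol closure faster than protodemercuration or β-elimination: mercury sits only on C2, the medium is near neutral, and the electron-poor cinnamate alkenes and the esters are inert to Hg(OCOCF3)2. The hydroxyl formed at C3 is the only free hydroxyl of the ring, so no later differentiation of the ring oxygens is needed.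

**Step 9**
Reactants: 13 tert-butyl (1R,2R,6R)-2-{[(E)-3-(3,4-diacetoxyphenyl)prop-2-enoyl]oxy}-6-hydroxy-4-oxocyclohexyl butanedioate; 4 (E)-3-(3,4-diacetoxyphenyl)prop-2-enoic acid; 14 2-isocyano-2,4,4-trimethylpentane
Product: 15 N-(2,4,4-trimethylpentan-2-yl)amide of 1,5-di-O-(3,4-di-O-acetylcaffeoyl)-4-O-(4-tert-butoxy-4-oxobutanoyl)quinic acid, (1S,3R,4R,5R)
Conditions: CH2Cl2 (1 M), rt, 48 h
Reagents that add atoms: none
Why: Passerini three-component reaction in which the isocyanide carbon should add to the acid-activated C1 ketone from the equatorial side, away from the syn-axial C3 hydroxyl, and acyl transfer within the imidate places the caffeoyl group on the former ketone oxygen, so O1 ends axial and cis to O3 with the carboxamide equatorial (1S).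

**Step 10**
Reactants: 15 N-(2,4,4-trimethylpentan-2-yl)amide of 1,5-di-O-(3,4-di-O-acetylcaffeoyl)-4-O-(4-tert-butoxy-4-oxobutanoyl)quinic acid
Product: 17 1,5-di-O-(3,4-di-O-acetylcaffeoyl)-4-O-succinylquinic acid, via primary amide 16 (not isolated)
Conditions: CF3CO2H/CH2Cl2 (1:1), rt; then NaNO2, 0 °C to rt; aqueous work-up
Reagents that add atoms: water, O
Why: Acidolysis removes the tert-butyl ester and the tertiary N-alkyl group through their cations to give primary amide 16, and nitrosative deamination then converts the amide through the acyl diazonium ion into the carboxylic acid, all without base so the esters and C1 are untouched.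

**Step 11**
Reactants: 17 1,5-di-O-(3,4-di-O-acetylcaffeoyl)-4-O-succinylquinic acid
Product: 18 1,5-di-O-caffeoyl-4-O-succinylquinic acid, (1S,3R,4R,5R)
Conditions: 3 M aq. HCl/acetone (1:3), rt; reversed-phase chromatography
Reagents that add atoms: none
Why: Acid-catalysed hydrolysis should cleave the four aryl acetates much faster than the alkyl cinnamate and succinate esters, and the absence of base avoids acyl migration between O3 and O4.

**Compound list**
1 | (R)-2,2-dimethyl-1,3-dioxolane-4-carbaldehyde (2,3-O-isopropylidene-D-glyceraldehyde) | O=C[C@H]1COC(C)(C)O1 | starting material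
2 | 3-bromoprop-1-yne (propargyl bromide) | BrCC#C | starting material
3 | (S)-1-[(R)-2,2-dimethyl-1,3-dioxolan-4-yl]but-3-yn-1-ol | C#CC[C@H](O)[C@H]1COC(C)(C)O1 | intermediate
4 | (E)-3-(3,4-diacetoxyphenyl)prop-2-enoic acid (di-O-acetylcaffeic acid) | CC(=O)Oc1ccc(/C=C/C(=O)O)cc1OC(C)=O | starting material
5 | (R)-1-[(R)-2,2-dimethyl-1,3-dioxolan-4-yl]but-3-yn-1-yl (E)-3-(3,4-diacetoxyphenyl)prop-2-enoate | C#CC[C@@H](OC(=O)/C=C/c1ccc(OC(C)=O)c(OC(C)=O)c1)[C@H]1COC(C)(C)O1 | intermediate
6 | (2R,3R)-1,2-dihydroxyhex-5-yn-3-yl (E)-3-(3,4-diacetoxyphenyl)prop-2-enoate | C#CC[C@@H](OC(=O)/C=C/c1ccc(OC(C)=O)c(OC(C)=O)c1)[C@H](O)CO | intermediate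
7 | (2R,3R)-2-hydroxy-1-(triethylsilyloxy)hex-5-yn-3-yl (E)-3-(3,4-diacetoxyphenyl)prop-2-enoate | C#CC[C@@H](OC(=O)/C=C/c1ccc(OC(C)=O)c(OC(C)=O)c1)[C@H](O)CO[Si](CC)(CC)CC | intermediate
8 | 4-tert-butoxy-4-oxobutanoic acid (mono-tert-butyl succinate) | CC(C)(C)OC(=O)CCC(=O)O | starting material
9 | tert-butyl (2R,3R)-3-{[(E)-3-(3,4-diacetoxyphenyl)prop-2-enoyl]oxy}-1-(triethylsilyloxy)hex-5-yn-2-yl butanedioate | C#CC[C@@H](OC(=O)/C=C/c1ccc(OC(C)=O)c(OC(C)=O)c1)[C@H](OC(=O)CCC(=O)OC(C)(C)C)CO[Si](CC)(CC)CC | intermediate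
10 | tert-butyl (2R,3R)-3-{[(E)-3-(3,4-diacetoxyphenyl)prop-2-enoyl]oxy}-1-hydroxyhex-5-yn-2-yl butanedioate | C#CC[C@@H](OC(=O)/C=C/c1ccc(OC(C)=O)c(OC(C)=O)c1)[C@H](OC(=O)CCC(=O)OC(C)(C)C)CO | intermediate
11 | tert-butyl (2S,3R)-3-{[(E)-3-(3,4-diacetoxyphenyl)prop-2-enoyl]oxy}-1-oxohex-5-yn-2-yl butanedioate | C#CC[C@@H](OC(=O)/C=C/c1ccc(OC(C)=O)c(OC(C)=O)c1)[C@H](OC(=O)CCC(=O)OC(C)(C)C)C=O | intermediate
12 | tert-butyl (2S,3R)-3-{[(E)-3-(3,4-diacetoxyphenyl)prop-2-enoyl]oxy}-1,5-dioxo-6-[(trifluoroacetoxy)mercurio]hexan-2-yl butanedioate | FC(F)(F)C(=O)O[Hg]CC(=O)C[C@@H](OC(=O)/C=C/c1ccc(OC(C)=O)c(OC(C)=O)c1)[C@H](OC(=O)CCC(=O)OC(C)(C)C)C=O | intermediate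
13 | tert-butyl (1R,2R,6R)-2-{[(E)-3-(3,4-diacetoxyphenyl)prop-2-enoyl]oxy}-6-hydroxy-4-oxocyclohexyl butanedioate (ketone at C1, OH at C3, succinate at O4, caffeate at O5) | CC(C)(C)OC(=O)CCC(=O)O[C@@H]1[C@H](O)CC(=O)C[C@H]1OC(=O)/C=C/c1ccc(OC(C)=O)c(OC(C)=O)c1 | intermediate
14 | 2-isocyano-2,4,4-trimethylpentane (1,1,3,3-tetramethylbutyl isocyanide) | [C-]#[N+]C(C)(C)CC(C)(C)C | starting material
15 | N-(2,4,4-trimethylpentan-2-yl)amide of 1,5-di-O-(3,4-di-O-acetylcaffeoyl)-4-O-(4-tert-butoxy-4-oxobutanoyl)quinic acid, (1S,3R,4R,5R) | CC(C)(C)OC(=O)CCC(=O)O[C@@H]1[C@H](O)C[C@@](OC(=O)/C=C/c2ccc(OC(C)=O)c(OC(C)=O)c2)(C(=O)NC(C)(C)CC(C)(C)C)C[C@H]1OC(=O)/C=C/c1ccc(OC(C)=O)c(OC(C)=O)c1 | intermediate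
16 | primary amide (C1 carboxamide) of 1,5-di-O-(3,4-di-O-acetylcaffeoyl)-4-O-succinylquinic acid | O=C(O)CCC(=O)O[C@@H]1[C@H](O)C[C@@](OC(=O)/C=C/c2ccc(OC(C)=O)c(OC(C)=O)c2)(C(N)=O)C[C@H]1OC(=O)/C=C/c1ccc(OC(C)=O)c(OC(C)=O)c1 | intermediate
17 | 1,5-di-O-(3,4-di-O-acetylcaffeoyl)-4-O-succinylquinic acid | O=C(O)CCC(=O)O[C@@H]1[C@H](O)C[C@@](OC(=O)/C=C/c2ccc(OC(C)=O)c(OC(C)=O)c2)(C(=O)O)C[C@H]1OC(=O)/C=C/c1ccc(OC(C)=O)c(OC(C)=O)c1 | intermediate
18 | 1,5-di-O-caffeoyl-4-O-succinylquinic acid, (1S,3R,4R,5R) | O=C(O)CCC(=O)O[C@@H]1[C@H](O)C[C@@](OC(=O)/C=C/c2ccc(O)c(O)c2)(C(=O)O)C[C@H]1OC(=O)/C=C/c1ccc(O)c(O)c1 | target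

**Step count and risks**
Total steps: 11. Longest linear sequence: 11 (from compound 1).

Most likely to fail:

Step 8. Protodemercuration of the α-mercurio ketone may outrun the aldol closure, so that the alkyne is only hydrated, or the chair control at C3 may erode. The fallback sets out from 11 and uses known chemistry. The terminal alkyne is brominated (N-bromosuccinimide, cat. AgNO3, acetone) to the bromoalkyne aldehyde F1. Hydration with Ph3PAuNTf2 (monovalent gold) in wet 1,2-dichloroethane gives the bromomethyl ketone aldehyde F2. SmI2 in THF at −78 °C then forms the trivalent samarium enolate, which closes in an intramolecular Reformatsky-type aldol through a chelated chair and comes back to the route at 13; a C3 epimer, if formed, would be removed by chromatography.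

Step 9. Facial selectivity of the isocyanide attack at C1 may be poor, because a small linear nucleophile also tolerates the axial approach. The fallback sets out from 13 and reinforces the axial shield. The C3 hydroxyl is silylated (Et3SiOTf, 2,6-lutidine, CH2Cl2, −78 °C) to the 3-O-triethylsilyl ketone F3. The Passerini reaction with 4 and 14 then gives the 3-O-triethylsilyl amide F4, in which equatorial attack is enforced by the bulky axial silyl ether. The conditions of step 10 remove the silyl ether together with the tert-butyl and N-alkyl groups, so the sequence comes back to the route at 17.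

Step 2. Activation of the hindered carbinol next to the dioxolane may lead to elimination or to incomplete inversion. The fallback sets out from 1 and avoids inversion altogether. Reagent-controlled propargylation with a diisopropyl tartrate-derived allenylboronate, whose enantiomer is chosen to add to the Re face of the aldehyde against the Felkin preference, gives (R)-1-[(R)-2,2-dimethyl-1,3-dioxolan-4-yl]but-3-yn-1-ol F5. Esterification of F5 with 4 (DIC, cat. DMAP, CH2Cl2, 0 °C) proceeds with retention and comes back to the route at 5.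

**Further compounds**
F1 | step 8 | tert-butyl (2S,3R)-6-bromo-3-{[(E)-3-(3,4-diacetoxyphenyl)prop-2-enoyl]oxy}-1-oxohex-5-yn-2-yl butanedioate | BrC#CC[C@@H](OC(=O)/C=C/c1ccc(OC(C)=O)c(OC(C)=O)c1)[C@H](OC(=O)CCC(=O)OC(C)(C)C)C=O
F2 | step 8 | tert-butyl (2S,3R)-6-bromo-3-{[(E)-3-(3,4-diacetoxyphenyl)prop-2-enoyl]oxy}-1,5-dioxohexan-2-yl butanedioate | BrCC(=O)C[C@@H](OC(=O)/C=C/c1ccc(OC(C)=O)c(OC(C)=O)c1)[C@H](OC(=O)CCC(=O)OC(C)(C)C)C=O
F3 | step 9 | tert-butyl (1S,2R,6R)-2-{[(E)-3-(3,4-diacetoxyphenyl)prop-2-enoyl]oxy}-4-oxo-6-(triethylsilyloxy)cyclohexyl butanedioate | CC(C)(C)OC(=O)CCC(=O)O[C@@H]1[C@H](O[Si](CC)(CC)CC)CC(=O)C[C@H]1OC(=O)/C=C/c1ccc(OC(C)=O)c(OC(C)=O)c1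
F4 | step 9 | 3-O-triethylsilyl ether of compound 15 | CC(C)(C)OC(=O)CCC(=O)O[C@@H]1[C@H](O[Si](CC)(CC)CC)C[C@@](OC(=O)/C=C/c2ccc(OC(C)=O)c(OC(C)=O)c2)(C(=O)NC(C)(C)CC(C)(C)C)C[C@H]1OC(=O)/C=C/c1ccc(OC(C)=O)c(OC(C)=O)c1
F5 | step 2 | (R)-1-[(R)-2,2-dimethyl-1,3-dioxolan-4-yl]but-3-yn-1-ol | C#CC[C@@H](O)[C@H]1COC(C)(C)O1
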